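**Retrosynthetic overview**

- Feature: in the target ring (C1=O, C2=C3, C4–OMe, C5H2, C6 quaternary) the allyl group on C6 and the enone β-carbon C3 can be tied together (allyl CH to C3) as a two-carbon bridge. C6 and C3 are then the bridgeheads of a bicyclo[2.2.2]oct-5-ene whose enol ether carbon is C1.
- Megaphone acetate ⇐ megaphone ⇐ enolate-triggered Grob fragmentation of the bicyclic CH2OTs silyl enol ether, which cuts the temporary bond to C3 and releases enone and allyl together.
- Bicycle ⇐ [4+2] cycloaddition of a (5R)-2-silyloxy-5-methoxy-1-alkylcyclohexa-1,3-diene with methyl acrylate (C6–CH2 bond, temporary C3–C bond, second ring).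
- Diene ⇐ 4-methoxy-6-alkylcyclohex-2-enone (kinetic dienolate silylation) ⇐ ring-closing metathesis of a vinyl ketone (first ring) ⇐ morpholine amide enolate + (S)-2-vinyloxirane.
- Side chain ⇐ catalytic asymmetric syn-crotylboration of 3,4,5-trimethoxybenzaldehyde. Ring order: cyclohexenone (step 9), bicyclic second ring (step 11), reopened in step 14.

Key step: step 11

Remark on the chemistry: the carbon α to the acyl group is formed as an epimer mixture in step 6 and is written without a descriptor until it becomes sp2 in step 10. (R)-TRIP is assumed to direct Re-face attack on this aryl aldehyde. Bicyclic compounds are numbered C1 (CH bridgehead), C2 (ester-derived carbon), C3 (CH2), C4 (quaternary bridgehead), C5(OSi)=C6, C7 (CH–OMe), C8 (CH2).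

**Route**

Step 1
Reactants: 1 3,4,5-trimethoxybenzaldehyde; 2 (Z)-crotylboronic acid pinacol ester
Product: 4 (1R,2S)-2-methyl-1-(3,4,5-trimethoxyphenyl)but-3-en-1-ol, via borate ester 3 (not isolated)
Conditions: (R)-TRIP (5 mol %), 4 Å MS, toluene, −30 °C; aq. work-up
Reagents that add atoms: none
Why: Chiral phosphoric acid-catalysed crotylboration through a closed chair (Zimmerman–Traxler) transition state: the (Z)-crotyl geometry gives the syn C1/C2 relationship and the catalyst, bound to the boronate oxygen, should direct attack to the aldehyde Re face (1R, hence 1R,2S).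

Step 2
Reactants: 4 (1R,2S)-2-methyl-1-(3,4,5-trimethoxyphenyl)but-3-en-1-ol
Product: 5 TBS ether of 4
Conditions: TBSOTf, 2,6-lutidine, CH2Cl2, 0 °C
Reagents that add atoms: tert-butyldimethylsilyl triflate CC(C)(C)[Si](C)(C)OS(=O)(=O)C(F)(F)F
Why: Silyl ether formation on a hindered secondary benzylic alcohol with the reactive triflate; no stereocentre is touched.

Step 3
Reactants: 5 TBS ether of 4
Product: 7 (3S,4R)-4-[(tert-butyldimethylsilyl)oxy]-3-methyl-4-(3,4,5-trimethoxyphenyl)butan-1-ol, via alkylborane 6 (not isolated)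
Conditions: 9-BBN, THF, 0 °C → rt; then NaOH, H2O2, 0 °C
Reagents that add atoms: hydrogen peroxide OO
Why: Brown hydroboration–oxidation: the bulky borane adds anti-Markovnikov to the terminal alkene and alkaline peroxide replaces boron by OH; the existing centres and the silyl ether are inert.

Step 4
Reactants: 7 primary alcohol
Product: 9 (3S,4R)-4-[(tert-butyldimethylsilyl)oxy]-3-methyl-4-(3,4,5-trimethoxyphenyl)butanoic acid, via aldehyde 8 (not isolated)
Conditions: TEMPO (20 mol %), PhI(OAc)2 (2.2 equiv), MeCN/H2O 1:1, rt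
Reagents that add atoms: water O
Why: Oxoammonium (TEMPO/PhI(OAc)2) oxidation takes the primary alcohol through the aldehyde hydrate to the acid under near-neutral conditions that spare the TBS ether and the electron-rich arene.

Step 5
Reactants: 9 carboxylic acid
Product: 11 morpholine amide of 9, via HOBt ester 10 (not isolated)
Conditions: morpholine (1.5 equiv), EDC·HCl, HOBt, CH2Cl2, 0 °C → rt
Reagents that add atoms: morpholine C1COCCN1
Why: Carbodiimide/HOBt amide coupling of an unhindered CH2CO2H group; the tertiary morpholine amide is chosen because its enolate opens epoxides without lactonising and it later acylates a Grignard reagent in the manner of a Weinreb amide.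

Step 6
Reactants: 11 morpholine amide; 12 (S)-2-vinyloxirane
Product: 14 γ-hydroxy amide (2R-carbinol; C2 epimers), via lithium enolate 13 (not isolated)
Conditions: LDA (1.1 equiv), LiCl, THF, −78 → 0 °C; then 12, 0 °C → rt; aq. NH4Cl
Reagents that add atoms: none
Why: Opening of a monosubstituted epoxide by a lithium amide enolate (the γ-hydroxy amide synthesis known for tertiary amides) at the unhindered terminal CH2, which leaves the (S)-epoxide centre untouched as the (R)-carbinol; the new α-centre is uncontrolled and is erased in step 10.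

Step 7
Reactants: 14 γ-hydroxy amide
Product: 15 γ-methoxy amide (C2 epimers)
Conditions: NaH, MeI, THF/DMF 4:1, 0 °C → rt
Reagents that add atoms: iodomethane CI
Why: Williamson O-methylation of the sodium alkoxide; a tertiary amide does not lactonise under base and its tertiary α-C–H is not removed by NaH.

Step 8
Reactants: 15 γ-methoxy amide
Product: 17 (6R)-6-methoxy-4-{(1R,2S)-1-[(tert-butyldimethylsilyl)oxy]-1-(3,4,5-trimethoxyphenyl)propan-2-yl}octa-1,7-dien-3-one (C4 epimers), via magnesium hemiaminal 16 (not isolated)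
Conditions: CH2=CHMgBr (3 equiv), THF, 0 °C → rt; inverse quench into cold 1 M HCl
Reagents that add atoms: vinylmagnesium bromide C=C[Mg]Br
Why: Acyl substitution of a morpholine amide by a Grignard reagent through a tetrahedral magnesium hemiaminal that collapses only on quench (Weinreb-type ketone synthesis), so over-addition is avoided; the cold acid quench protonates the released morpholine before it can add to the vinyl ketone.

Step 9
Reactants: 17 vinyl ketone
Product: 18 (4R)-4-methoxy-6-{(1R,2S)-1-[(tert-butyldimethylsilyl)oxy]-1-(3,4,5-trimethoxyphenyl)propan-2-yl}cyclohex-2-en-1-one (C6 epimers)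
Conditions: Hoveyda–Grubbs II (5 mol %), CH2Cl2 (5 mM), 40 °C
Reagents that add atoms: none
Why: Ring-closing metathesis between the allylic-ether alkene (initiation site) and the vinyl ketone closes the six-membered enone with loss of ethylene; no stereocentre is involved.

Step 10
Reactants: 18 cyclohexenone
Product: 20 (5R)-2-[(tert-butyldimethylsilyl)oxy]-5-methoxy-1-{(1R,2S)-1-[(tert-butyldimethylsilyl)oxy]-1-(3,4,5-trimethoxyphenyl)propan-2-yl}cyclohexa-1,3-diene, via lithium dienolate 19 (not isolated)
Conditions: LDA (1.2 equiv), THF, −78 °C; TBSOTf, −78 °C; Et3N quench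
Reagents that add atoms: tert-butyldimethylsilyl triflate CC(C)(C)[Si](C)(C)OS(=O)(=O)C(F)(F)F
Why: Kinetic α′-deprotonation of the enone and O-silylation give the cross-conjugated 2-silyloxy diene, both C6 epimers converging on one compound, while the γ-proton at C4 and hence the methoxy centre are left alone at −78 °C.

Step 11
Reactants: 20 2-silyloxy diene; 21 methyl acrylate
Product: 22 methyl (1S,2S,4R,7R)-5-[(tert-butyldimethylsilyl)oxy]-7-methoxy-4-{(1R,2S)-1-[(tert-butyldimethylsilyl)oxy]-1-(3,4,5-trimethoxyphenyl)propan-2-yl}bicyclo[2.2.2]oct-5-ene-2-carboxylate (ester endo; OMe syn to the C5=C6 bridge)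
Conditions: 21 (10 equiv), BHT (cat.), toluene, 110 °C, sealed base-washed tube
Reagents that add atoms: none
Why: This is a thermal normal-electron-demand Diels–Alder reaction, concerted but asynchronous: the diene HOMO is largest at C1, so the bond from diene C1 to the acrylate CH2 forms ahead of the bond from diene C4 to the acrylate α-carbon. The closest known reaction type is the cycloaddition of 2-silyloxycyclohexa-1,3-dienes (kinetic dienol ethers of cyclohexenones) with acrylates to give bicyclo[2.2.2]oct-5-ene silyl enol ethers. The second ring is closed by suprafacial bonding of both diene termini to the two alkene carbons of 21, an intermolecular [4+2] annulation across the 1,4-positions of the existing six-membered ring. The two bridgehead centres (diene C1 and C4, which become C4 and C1 of 22) are set together by the face attacked: the acrylate should come anti to the C5 methoxy group, and the same face is open at the other terminus because A(1,3) strain against the 2-OTBS group holds the side-chain C–H in the diene plane, with CH3 on that face and the large CH(OTBS)Ar group on the methoxy face. The ester centre C2 follows the endo (Alder) preference and is inconsequential because it becomes sp2 in step 14. The step needs "para" regiochemistry (acrylate CH2 to the substituted terminus), which the 2-silyloxy donor secures over the weaker 1-alkyl group, and the facial selectivity just described; BHT and base-washed glass guard against acrylate polymerisation and diene aromatisation.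

Step 12
Reactants: 22 bicyclic ester
Product: 24 primary alcohol (C2–CH2OH; all centres as in 22), via aldehyde 23 (not isolated)
Conditions: DIBAL-H (3 equiv), CH2Cl2, −78 → 0 °C; Rochelle salt
Reagents that add atoms: none
Why: Hydride reduction of the methyl ester through the aldehyde to the primary alcohol; the TBS enol ether, which masks the ketone, and the TBS ether are inert to DIBAL-H and the work-up is neutral.

Step 13
Reactants: 24 primary alcohol
Product: 25 primary tosylate (C2–CH2OTs; all centres as in 22)
Conditions: TsCl, Et3N, DMAP (cat.), CH2Cl2, 0 °C → rt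
Reagents that add atoms: p-toluenesulfonyl chloride Cc1ccc(cc1)S(Cl)(=O)=O
Why: Sulfonylation of an unhindered primary alcohol under basic conditions that leave the silyl enol ether intact.

Step 14
Reactants: 25 primary tosylate
Product: 28 megaphone, via ammonium enolate 26 (not isolated), via megaphone TBS ether 27 (not isolated)
Conditions: TBAF (3.5 equiv, dried over 4 Å MS), THF, −20 °C → rt; aq. NH4Cl
Reagents that add atoms: none
Why: Proposed new method: fluoride cleaves the enol silyl ether to the naked ammonium enolate 26, in which the nucleophilic carbon C6 adjoins bridgehead C1 and the C1–C2 σ bond is held about 30° from the enolate π axis (the alignment of a retro-Diels–Alder); electron push from C6 to C1 can therefore break C1–C2 while C2=CH2 forms and tosylate leaves from an antiperiplanar rotamer, a carbanion (enolate)-triggered Grob 1,4-fragmentation whose closest known types are the Grob/Wharton fragmentation of γ-sulfonyloxy alkoxides and the retro-Michael opening of bicyclo[2.2.2]octanones; it is driven by loss of the bicycle and formation of the conjugated enone and tosylate, the quaternary and methoxy centres are not touched, C6 is the only enolisable position so a ketone formed by stray protonation returns to the same enolate, and excess fluoride then removes the benzylic TBS group from 27.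

Step 15
Reactants: 28 megaphone
Product: 29 megaphone acetate
Conditions: Ac2O, pyridine, DMAP (cat.), CH2Cl2, rt
Reagents that add atoms: acetic anhydride CC(=O)OC(C)=O
Why: DMAP-catalysed acyl transfer to the secondary benzylic alcohol; the enone, allyl and methyl ether groups are inert and no stereocentre is touched.

**Compound list**

1 | 3,4,5-trimethoxybenzaldehyde | COc1cc(C=O)cc(OC)c1OC | starting material
2 | (Z)-crotylboronic acid pinacol ester | C/C=C\CB1OC(C)(C)C(C)(C)O1 | starting material
3 | pinacol borate ester of 4 (formed in situ) | C=C[C@H](C)[C@@H](OB1OC(C)(C)C(C)(C)O1)c1cc(OC)c(OC)c(OC)c1 | intermediate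
4 | (1R,2S)-2-methyl-1-(3,4,5-trimethoxyphenyl)but-3-en-1-ol | C=C[C@H](C)[C@@H](O)c1cc(OC)c(OC)c(OC)c1 | intermediate
5 | tert-butyldimethyl{[(1R,2S)-2-methyl-1-(3,4,5-trimethoxyphenyl)but-3-en-1-yl]oxy}silane | C=C[C@H](C)[C@@H](O[Si](C)(C)C(C)(C)C)c1cc(OC)c(OC)c(OC)c1 | intermediate
6 | B-alkyl-9-BBN adduct of 5, boron on the terminal carbon (formed in situ) | C1CCC2CCCC1B2CC[C@H](C)[C@@H](O[Si](C)(C)C(C)(C)C)c1cc(OC)c(OC)c(OC)c1 | intermediate
7 | (3S,4R)-4-[(tert-butyldimethylsilyl)oxy]-3-methyl-4-(3,4,5-trimethoxyphenyl)butan-1-ol | OCC[C@H](C)[C@@H](O[Si](C)(C)C(C)(C)C)c1cc(OC)c(OC)c(OC)c1 | intermediate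
8 | (3S,4R)-4-[(tert-butyldimethylsilyl)oxy]-3-methyl-4-(3,4,5-trimethoxyphenyl)butanal (formed in situ) | O=CC[C@H](C)[C@@H](O[Si](C)(C)C(C)(C)C)c1cc(OC)c(OC)c(OC)c1 | intermediate
9 | (3S,4R)-4-[(tert-butyldimethylsilyl)oxy]-3-methyl-4-(3,4,5-trimethoxyphenyl)butanoic acid | OC(=O)C[C@H](C)[C@@H](O[Si](C)(C)C(C)(C)C)c1cc(OC)c(OC)c(OC)c1 | intermediate
10 | benzotriazol-1-yl ester of 9 (formed in situ) | O=C(C[C@H](C)[C@@H](O[Si](C)(C)C(C)(C)C)c1cc(OC)c(OC)c(OC)c1)On1nnc2ccccc12 | intermediate
11 | (3S,4R)-4-[(tert-butyldimethylsilyl)oxy]-3-methyl-1-(morpholin-4-yl)-4-(3,4,5-trimethoxyphenyl)butan-1-one | O=C(C[C@H](C)[C@@H](O[Si](C)(C)C(C)(C)C)c1cc(OC)c(OC)c(OC)c1)N1CCOCC1 | intermediate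
12 | (S)-2-vinyloxirane | C=C[C@H]1CO1 | starting material
13 | lithium (Z)-enolate of 11 (formed in situ) | [Li]O/C(=C\[C@H](C)[C@@H](O[Si](C)(C)C(C)(C)C)c1cc(OC)c(OC)c(OC)c1)N1CCOCC1 | intermediate
14 | (3S,4R)-4-[(tert-butyldimethylsilyl)oxy]-2-[(2R)-2-hydroxybut-3-en-1-yl]-3-methyl-1-(morpholin-4-yl)-4-(3,4,5-trimethoxyphenyl)butan-1-one, both C2 epimers | C=C[C@H](O)CC(C(=O)N1CCOCC1)[C@H](C)[C@@H](O[Si](C)(C)C(C)(C)C)c1cc(OC)c(OC)c(OC)c1 | intermediate
15 | (3S,4R)-4-[(tert-butyldimethylsilyl)oxy]-2-[(2R)-2-methoxybut-3-en-1-yl]-3-methyl-1-(morpholin-4-yl)-4-(3,4,5-trimethoxyphenyl)butan-1-one, both C2 epimers | C=C[C@H](OC)CC(C(=O)N1CCOCC1)[C@H](C)[C@@H](O[Si](C)(C)C(C)(C)C)c1cc(OC)c(OC)c(OC)c1 | intermediate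
16 | bromomagnesium hemiaminal from vinyl addition to 15 (formed in situ) | C=C[C@H](OC)CC(C(O[Mg]Br)(C=C)N1CCOCC1)[C@H](C)[C@@H](O[Si](C)(C)C(C)(C)C)c1cc(OC)c(OC)c(OC)c1 | intermediate
17 | (6R)-6-methoxy-4-{(1R,2S)-1-[(tert-butyldimethylsilyl)oxy]-1-(3,4,5-trimethoxyphenyl)propan-2-yl}octa-1,7-dien-3-one, both C4 epimers | C=C[C@H](OC)CC(C(=O)C=C)[C@H](C)[C@@H](O[Si](C)(C)C(C)(C)C)c1cc(OC)c(OC)c(OC)c1 | intermediate
18 | (4R)-4-methoxy-6-{(1R,2S)-1-[(tert-butyldimethylsilyl)oxy]-1-(3,4,5-trimethoxyphenyl)propan-2-yl}cyclohex-2-en-1-one, both C6 epimers | CO[C@@H]1CC(C(=O)C=C1)[C@H](C)[C@@H](O[Si](C)(C)C(C)(C)C)c1cc(OC)c(OC)c(OC)c1 | intermediate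
19 | lithium cross-conjugated dienolate of 18 (formed in situ) | CO[C@@H]1CC(=C(O[Li])C=C1)[C@H](C)[C@@H](O[Si](C)(C)C(C)(C)C)c1cc(OC)c(OC)c(OC)c1 | intermediate
20 | (5R)-2-[(tert-butyldimethylsilyl)oxy]-5-methoxy-1-{(1R,2S)-1-[(tert-butyldimethylsilyl)oxy]-1-(3,4,5-trimethoxyphenyl)propan-2-yl}cyclohexa-1,3-diene | CO[C@@H]1CC(=C(O[Si](C)(C)C(C)(C)C)C=C1)[C@H](C)[C@@H](O[Si](C)(C)C(C)(C)C)c1cc(OC)c(OC)c(OC)c1 | intermediate
21 | methyl acrylate | C=CC(=O)OC | starting material
22 | methyl (1S,2S,4R,7R)-5-[(tert-butyldimethylsilyl)oxy]-7-methoxy-4-{(1R,2S)-1-[(tert-butyldimethylsilyl)oxy]-1-(3,4,5-trimethoxyphenyl)propan-2-yl}bicyclo[2.2.2]oct-5-ene-2-carboxylate; ester endo (syn to C5=C6), OMe syn to C5=C6 | COC(=O)[C@H]1C[C@]2([C@H](C)[C@@H](O[Si](C)(C)C(C)(C)C)c3cc(OC)c(OC)c(OC)c3)C[C@@H](OC)[C@H]1C=C2O[Si](C)(C)C(C)(C)C | intermediate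
23 | 2-carbaldehyde corresponding to 22, all centres as in 22 (formed in situ) | O=C[C@H]1C[C@]2([C@H](C)[C@@H](O[Si](C)(C)C(C)(C)C)c3cc(OC)c(OC)c(OC)c3)C[C@@H](OC)[C@H]1C=C2O[Si](C)(C)C(C)(C)C | intermediate
24 | 2-(hydroxymethyl) compound corresponding to 22, all centres as in 22 | OC[C@H]1C[C@]2([C@H](C)[C@@H](O[Si](C)(C)C(C)(C)C)c3cc(OC)c(OC)c(OC)c3)C[C@@H](OC)[C@H]1C=C2O[Si](C)(C)C(C)(C)C | intermediate
25 | 2-[(p-tolylsulfonyloxy)methyl] compound corresponding to 22, all centres as in 22 | Cc1ccc(cc1)S(=O)(=O)OC[C@H]1C[C@]2([C@H](C)[C@@H](O[Si](C)(C)C(C)(C)C)c3cc(OC)c(OC)c(OC)c3)C[C@@H](OC)[C@H]1C=C2O[Si](C)(C)C(C)(C)C | intermediate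
26 | tetrabutylammonium C5 enolate from 25 (formed in situ) | Cc1ccc(cc1)S(=O)(=O)OC[C@H]1C[C@]2([C@H](C)[C@@H](O[Si](C)(C)C(C)(C)C)c3cc(OC)c(OC)c(OC)c3)C[C@@H](OC)[C@H]1C=C2[O-].CCCC[N+](CCCC)(CCCC)CCCC | intermediate
27 | megaphone TBS ether, (4R,6R)-6-allyl-6-{(1R,2S)-1-[(tert-butyldimethylsilyl)oxy]-1-(3,4,5-trimethoxyphenyl)propan-2-yl}-4-methoxycyclohex-2-en-1-one (formed in situ) | C=CC[C@]1([C@H](C)[C@@H](O[Si](C)(C)C(C)(C)C)c2cc(OC)c(OC)c(OC)c2)C[C@@H](OC)C=CC1=O | intermediate
28 | megaphone, (4R,6R)-6-allyl-6-[(1R,2S)-1-hydroxy-1-(3,4,5-trimethoxyphenyl)propan-2-yl]-4-methoxycyclohex-2-en-1-one | C=CC[C@]1([C@H](C)[C@@H](O)c2cc(OC)c(OC)c(OC)c2)C[C@@H](OC)C=CC1=O | intermediate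
29 | megaphone acetate, (4R,6R)-6-allyl-6-[(1R,2S)-1-acetoxy-1-(3,4,5-trimethoxyphenyl)propan-2-yl]-4-methoxycyclohex-2-en-1-one | C=CC[C@]1([C@H](C)[C@@H](OC(C)=O)c2cc(OC)c(OC)c(OC)c2)C[C@@H](OC)C=CC1=O | target

**Step count**

Total: 15 steps. Longest linear sequence: 15 steps, from 1.

**Steps most likely to fail**

Step 14 (the proposed new method). The enolate may close onto the neighbouring tosylate by C-alkylation, or be protonated to the ketone and then lose the tosylate by fluoride displacement or elimination, instead of cleaving C1–C2. The fallback uses known chemistry and sets out from enone 18. Its lithium dienolate 19 (LDA, THF, −78 °C, as in step 10) is C-allylated with allyl iodide (DMPU, −78 → −20 °C), an ordinary α′-alkylation of a cyclohexenone enolate that forms the quaternary centre directly. The electrophile should enter anti to the C4 methoxy group and to the CH(OTBS)Ar group for the reasons given in step 11, and any O-allyl dienol ether formed would reach the same compound by Claisen rearrangement on warming. This gives megaphone TBS ether 27, where the fallback rejoins the route; 27 is desilylated with TBAF as in the second stage of step 14 to give 28.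

Step 11 (key step). Bond formation at the fully substituted diene terminus may be slow enough for aromatisation of the diene by loss of methanol, a 1,5-hydrogen shift or acrylate polymerisation to compete, and facial selectivity may erode at the temperature needed. The fallback replaces the thermal cycloaddition by the anionic tandem Michael–Michael annulation. It sets out from enone 18: the lithium dienolate 19 is treated with methyl acrylate 21 (THF, −78 °C → rt). The enolate carbon adds to the acrylate CH2 and the resulting ester enolate closes onto the enone β-carbon, giving after aqueous work-up the bicyclic keto ester F1. Soft enolisation of F1 at its only enolisable ketone position (TBSOTf, Et3N, CH2Cl2, 0 °C) returns the route to 22.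

Step 6. Attack may leak to the allylic epoxide carbon or to the vinyl terminus (SN2′), and the base may isomerise the vinyl epoxide. The fallback removes the allylic site and installs the vinyl group afterwards. It sets out from amide 11: the enolate 13 opens (R)-epichlorohydrin at its epoxide CH2 (THF, −78 °C → rt). The resulting lithium chlorohydrin alkoxide F2 closes in the flask to the terminal epoxy amide F3. Dimethylsulfonium methylide (Me3S+ I−, n-BuLi, THF, −10 °C → rt) then opens F3 at its CH2 and eliminates dimethyl sulfide, the known one-carbon conversion of a terminal epoxide into an allylic alcohol, and the route is rejoined at 14.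

**Further compounds**

F0 | step 14 | none | none
F1 | step 11 | methyl 7-methoxy-5-oxo-4-{(1R,2S)-1-[(tert-butyldimethylsilyl)oxy]-1-(3,4,5-trimethoxyphenyl)propan-2-yl}bicyclo[2.2.2]octane-2-carboxylate, centres as in 22 | COC(=O)[C@H]1C[C@]2([C@H](C)[C@@H](O[Si](C)(C)C(C)(C)C)c3cc(OC)c(OC)c(OC)c3)C[C@@H](OC)[C@H]1CC2=O
F2 | step 6 | lithium alkoxide of (3S,4R)-4-[(tert-butyldimethylsilyl)oxy]-2-[(2R)-3-chloro-2-hydroxypropyl]-3-methyl-1-(morpholin-4-yl)-4-(3,4,5-trimethoxyphenyl)butan-1-one, C2 epimers, formed in situ | O=C(C(C[C@@H](O[Li])CCl)[C@H](C)[C@@H](O[Si](C)(C)C(C)(C)C)c1cc(OC)c(OC)c(OC)c1)N1CCOCC1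
F3 | step 6 | (3S,4R)-4-[(tert-butyldimethylsilyl)oxy]-3-methyl-1-(morpholin-4-yl)-2-{[(2R)-oxiran-2-yl]methyl}-4-(3,4,5-trimethoxyphenyl)butan-1-one, C2 epimers | O=C(C(C[C@@H]1CO1)[C@H](C)[C@@H](O[Si](C)(C)C(C)(C)C)c1cc(OC)c(OC)c(OC)c1)N1CCOCC1
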